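## Structural features

The target is a flavone: benzene ring A is fused to the 4-pyranone ring C, and aryl ring B is attached at C2 through the C2–C1' bond; there is no stereocentre. Ring A is fully substituted (O1, 5-OH, 6-OMe, 7-OH, 8-OMe around C4a), and its oxygen pattern is mirror-symmetric about the C4a–C7 axis once ring C is opened. Ring B carries 2'-OMe, 3'-OH and 6'-OH, so C1' is flanked on both sides by oxygenated carbons, and ring B is a hydroquinone (3'-OH para to 6'-OH) that is sensitive to air and base. Hydroxyls and methyl ethers must stay distinguishable throughout, so the hydroxyls travel as benzyl or acetal ethers and no O-methylation or O-demethylation is planned. The real difficulties are the hindered C2–C1' bond, the pentaoxygenated ring A, and the ring B pattern with a substituent between two oxygens, which electrophilic substitution does not deliver. The key step uses two adjacencies: the 6'-oxygen is next to C1' and C3–H is next to C2. A carboxyl carbon on C3, esterified with the 6'-oxygen, lets C2 and C1' meet in a six-membered lactone ring closure, and that carbon can be expelled later as CO2.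

## Logic of the disconnections

**23 to 20.** The C3–H bond and the free 6'-OH and 3'-OH of 23 are traced back to a C3 carboxyl carbon held in a lactone with O6', and to an acetal on O3'. This reinstates the bridge that the key step needs. The forward step must cleave the acetal (21), hydrolyse the lactone (22) and lose CO2. The C3 acid is a β-keto acid on an sp2 carbon, so CO2 can leave only after water has added reversibly to C2; a transient ring-opened 1,3-diketone must therefore be expected. For that reason ring A is deprotected first: its chelated carbonyl and its symmetric oxygen pattern make reclosure through ring A oxygen the favoured and degenerate outcome.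

**20 to 19.** The two O–H bonds at C5 and C7 are traced back to O–benzyl bonds. Benzyl ethers are inert to the palladium step and are removed by hydrogenolysis without touching methyl ethers, the lactone or the acetal.

**19 to 18 (key disconnection).** The C2–C1' bond is cut. This removes the one hindered biaryl-type bond and leaves an ester whose two halves are simple aromatic building blocks. The forward step must activate C1' (through bromine) and C2–H selectively and must keep the activated aryl ester intact under base.

**18 to 9 and 17.** The ester C–O bond between the C3 carboxyl carbon and O6' is cut, which makes the route convergent. The forward esterification must cope with a phenol ortho to bromine and must not touch the acid-labile acetal or the electrophilic C2.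

**9 to 8 to 7.** The carboxyl is traced back to a formyl group (8). Ring C is then opened at O1–C2 and at the bonds from C3 to C2 and to the formyl carbon, which leads to the methyl ketone 7 and two one-carbon units. The forward step is the standard double formylation and cyclisation of a 2-hydroxyaryl methyl ketone.

**7 to 6 to 4.** One O–benzyl bond is cut (6). Mono-alkylation is secure because the two hydroxyls of 6 are equivalent and the second one becomes hydrogen-bonded. The aryl–acetyl bond is then cut (through 5) to give 4, whose only free ring carbon lies between two hydroxyls.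

**4 to 3 to 2 to 1.** Two aryl C–O bonds are traced back to C–Br bonds (3), then to C–H bonds (2). The O–benzyl bond of 2 leads to commercial 1. Capping the oxygen of 1 is what steers both brominations away from the para position and onto the carbons that must become oxygenated.

**17 to 14.** The C–Br bond is cut (through 16 and 15) and the phenol oxygen is masked as an acetal (14). The forward step is a directed lithiation between two oxygens. It needs a directing acetal that can be removed beside the acetal on the neighbouring oxygen.

**14 to 13 to 11 to 10.** The directing acetal is removed (13). The aryl C–O bond is traced back to an aryl–CHO bond (11, through 12), and the remaining acetal to the free phenol of commercial 10. The aldehyde of 11 has no free ortho or para hydroxyl, so the forward oxidation is planned with a peracid and not with alkaline peroxide.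

## Other disconnections considered

**Alternative 1:** The cut is the C2=C3 double bond of ring C.

- **Key step.** The product would be 5,7-bis(benzyloxy)-2-[3,6-bis(benzyloxy)-2-methoxyphenyl]-6,8-dimethoxy-4H-chromen-4-one A1. It would form when the ylide ester 3,5-bis(benzyloxy)-2,4-dimethoxy-6-[(triphenylphosphoranylidene)acetyl]phenyl 3,6-bis(benzyloxy)-2-methoxybenzoate A2 is heated in toluene: the ylide carbon (C3) adds to the ester carbonyl (C2) and the phosphine oxide is expelled.
- **In favour.** The conditions are neutral. The C2–C1' bond enters as an ordinary aryl–carboxyl bond. Only one kind of protecting group is used, so A1 is a single hydrogenolysis from the target. There is no carboxyl carbon to remove and no ring B phenol that could compete for ring closure.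
- **Against.** The ester carbonyl that must be attacked lies between 2'-OMe and 6'-OBn, and the stabilised ylide is a weak nucleophile. The ester must also first be made on the hydrogen-bonded, di-ortho-substituted phenol oxygen of 7. The congestion at C1' therefore has to be overcome twice. A2 further requires α-bromination of the very electron-rich ketone and phosphonium salt formation.
- **Comparison.** On structure, both plans start from 7 and a ring B unit of similar cost. On mechanism, Alternative 1 is the better-precedented plan, since carbonyl olefination to chromones is established and the chosen C–H arylation is untested on this substrate class. On protecting groups and endgame, Alternative 1 is also the better plan. On step economy the two are about equal. The chosen plan's only advantage is that it turns the congestion at C1' into proximity.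

**Alternative 2:** The cuts are C4a–C8a (ring A) and O1–C2 (ring C).

- **Key step.** The product would be 5,7-dihydroxy-6,8-dimethoxy-2-[2-methoxy-3,6-bis(methoxymethoxy)phenyl]-4H-chromen-4-one A3. Mg(OMe)2 in methanol would open the pyranone 4-hydroxy-3,5-dimethoxy-6-{4-[2-methoxy-3,6-bis(methoxymethoxy)phenyl]-2-oxobut-3-yn-1-yl}-2H-pyran-2-one A4 to a chelated triketo ester. The C4a methylene would then attack the ester carbon in a Claisen condensation that closes ring A, and the new phenoxide would add 6-endo-dig to the ynone to close ring C.
- **In favour.** Ring A appears with all five oxygens in one operation, without aromatic substitution chemistry and without protecting groups on ring A. Because the new ring A is symmetric, either phenoxide gives A3; on this point the plan is the equal of the chosen one. A3 is one mild acid step from the target, which is the shortest endgame of all and better than the chosen one.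
- **Against.** A4 must first be built. A pyranone with two adjacent methoxyls and an acetylenic ketone on a di-ortho-substituted aryl would probably cost as many steps as the whole chosen route to 18, through base-sensitive intermediates. In the key step methoxide could add to the ynone before any phenoxide exists. The open chain could also close by aldol condensation to a resorcylate instead of by Claisen condensation. The two α-methoxy groups change the enolisation pattern relative to the unsubstituted polyketides for which this chemistry is known.
- **Comparison.** On structure the plan is more economical in protecting groups. On mechanism it is less controllable. On step economy it is better at the end and probably worse overall.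

**Alternative 3:** The cut is the C5'–C6' bond, so that ring B is written as a quinone.

- **Key step.** The product would be 2-[5,7-bis(benzyloxy)-6,8-dimethoxy-4-oxo-4H-chromen-2-yl]-3-methoxy-1,4-benzoquinone A5. Heating racemic 2-[5,7-bis(benzyloxy)-6,8-dimethoxy-4-oxo-4H-chromen-2-yl]-4-ethynyl-4-hydroxy-3-methoxycyclobut-2-en-1-one A6 in p-xylene would cause 4π-electrocyclic opening to an alkynyl vinylketene. The ketene carbon (C6') would bond to the alkyne terminus (C5'), and hydrogen transfer would give the quinone (Moore rearrangement). A6 would come from dimethyl squarate A7.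
- **In favour.** The ring B pattern is fixed by construction from A7: the methoxy carbon sits next to the chromone-bearing carbon and the two carbonyl carbons become C3' and C6'. No directed lithiation and no halogen are needed, which is better than the chosen plan on ring B regiocontrol. A quinone is the oxidised form of ring B, so one final hydrogenation would reduce it and remove the benzyl ethers, a one-step endgame that is also better.
- **Against.** C2 of the chromone must be bonded to a squarate carbon, and a 2-metallated chromone suitable for addition to A7 is not a comfortable reagent; a cross-coupling detour would be needed. The acetylide must add to the correct carbonyl. The thermolysis can also close a five-membered alkylidene cyclopentenedione. A5 is a strongly electrophilic quinone attached to an electron-poor heterocycle.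
- **Comparison.** On structure the plan is attractive for ring B. On mechanism the rearrangement is known but has a competing ring size. On step economy it is no shorter, because the chromone half with a C2 handle costs about as much as 9 and three or four further steps follow.

Key step: step 13

## Route

Remark on the chemistry: the target has no stereocentre. The acetal carbon of 14 and 16 is the only stereocentre on the way; it is racemic and is removed in step 11.

Step 1
Reactants: 1 2,6-dimethoxyphenol (syringol)
Product: 2 2-(benzyloxy)-1,3-dimethoxybenzene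
Conditions: BnBr, K2CO3, DMF, 60 °C
Reagents that add atoms: benzyl bromide, BrCc1ccccc1
Why: Williamson etherification of an acidic phenol; the benzyl group is the later 7-O-benzyl ether and caps the oxygen so that bromination is steered away from the para position.

Step 2
Reactants: 2 2-(benzyloxy)-1,3-dimethoxybenzene
Product: 3 3-(benzyloxy)-1,5-dibromo-2,4-dimethoxybenzene
Conditions: NBS (2.2 equiv), MeCN, 0 °C → 40 °C, dark
Reagents that add atoms: N-bromosuccinimide, O=C1CCC(=O)N1Br
Why: Electrophilic aromatic bromination; in a 1,2,3-trialkoxybenzene the twisted central alkoxy group donates poorly, so both brominations should go ortho to one methoxyl and para to the other, and the unactivated benzyl ring is not attacked.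

Step 3
Reactants: 3 3-(benzyloxy)-1,5-dibromo-2,4-dimethoxybenzene
Product: 4 5-(benzyloxy)-4,6-dimethoxybenzene-1,3-diol
Conditions: Pd2(dba)3 (cat.), t-BuXPhos (cat.), KOH, 1,4-dioxane/H2O, 100 °C, argon; then cold aq. HCl
Reagents that add atoms: potassium hydroxide, [K+].[OH-]
Why: Palladium-catalysed hydroxylation of aryl bromides with hydroxide, in which a bulky biarylphosphine promotes C–O reductive elimination; each bromide has only one ortho substituent, and the electron-rich diol is kept under argon.

Step 4
Reactants: 4 5-(benzyloxy)-4,6-dimethoxybenzene-1,3-diol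
Product: 6 1-[4-(benzyloxy)-2,6-dihydroxy-3,5-dimethoxyphenyl]ethan-1-one, via ketiminium chloride 5 (not isolated)
Conditions: MeCN, ZnCl2, HCl (g), Et2O, 0 °C; then H2O, 100 °C
Reagents that add atoms: acetonitrile, CC#N; water, O
Why: Houben–Hoesch acylation; the nitrilium species attacks the only free ring carbon, which lies between two hydroxyls as in phloroglucinol, and hot water hydrolyses the ketiminium salt, while dry HCl in ether should spare the benzyl ether.

Step 5
Reactants: 6 1-[4-(benzyloxy)-2,6-dihydroxy-3,5-dimethoxyphenyl]ethan-1-one
Product: 7 1-[2,4-bis(benzyloxy)-6-hydroxy-3,5-dimethoxyphenyl]ethan-1-one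
Conditions: BnBr (1.05 equiv), K2CO3, acetone, reflux
Reagents that add atoms: benzyl bromide, BrCc1ccccc1
Why: Williamson mono-benzylation; the two hydroxyls of 6 are equivalent, and after the first alkylation the remaining one is held in a hydrogen bond to the ketone and is much less nucleophilic.

Step 6
Reactants: 7 1-[2,4-bis(benzyloxy)-6-hydroxy-3,5-dimethoxyphenyl]ethan-1-one
Product: 8 5,7-bis(benzyloxy)-6,8-dimethoxy-4-oxo-4H-chromene-3-carbaldehyde
Conditions: POCl3, DMF, 0 °C → 50 °C; then aq. NaOAc
Reagents that add atoms: N,N-dimethylformamide, CN(C)C=O; water, O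
Why: Vilsmeier–Haack double formylation of the acetyl methyl group, ring closure through the phenol oxygen and hydrolysis, the standard route from 2-hydroxyaryl methyl ketones to 3-formylchromones.

Step 7
Reactants: 8 5,7-bis(benzyloxy)-6,8-dimethoxy-4-oxo-4H-chromene-3-carbaldehyde
Product: 9 5,7-bis(benzyloxy)-6,8-dimethoxy-4-oxo-4H-chromene-3-carboxylic acid
Conditions: NaClO2, NaH2PO4, 2-methyl-2-butene, t-BuOH/THF/H2O, rt
Reagents that add atoms: sodium chlorite, [Na+].[O-]Cl=O
Why: Pinnick oxidation; chlorous acid oxidises the aldehyde without touching the C2=C3 bond or the benzyl ethers, and the alkene removes the hypochlorous acid formed.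

Step 8
Reactants: 10 vanillin (4-hydroxy-3-methoxybenzaldehyde)
Product: 11 3-methoxy-4-(methoxymethoxy)benzaldehyde
Conditions: MOMCl, K2CO3, acetone, 0 °C → rt
Reagents that add atoms: chloromethyl methyl ether, COCCl
Why: O-alkylation of the phenoxide; the MOM acetal is the protecting group of the future 3'-oxygen and tolerates peracid, organolithium, base and palladium.

Step 9
Reactants: 11 3-methoxy-4-(methoxymethoxy)benzaldehyde
Product: 13 3-methoxy-4-(methoxymethoxy)phenol, via aryl formate 12 (not isolated)
Conditions: mCPBA, CH2Cl2, 0 °C → rt; aq. NaHCO3 wash; then K2CO3 (cat.), MeOH, rt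
Reagents that add atoms: 3-chloroperbenzoic acid, OOC(=O)c1cccc(Cl)c1
Why: Baeyer–Villiger oxidation, in which the electron-rich aryl group migrates to give the formate, followed by methanolysis; a peracid is used because the Dakin oxidation with alkaline peroxide needs a free ortho or para hydroxyl.

Step 10
Reactants: 13 3-methoxy-4-(methoxymethoxy)phenol
Product: 14 2-[3-methoxy-4-(methoxymethoxy)phenoxy]oxane (racemic)
Conditions: 3,4-dihydro-2H-pyran, PPTS (cat.), CH2Cl2, rt
Reagents that add atoms: 3,4-dihydro-2H-pyran, C1=COCCC1
Why: Acid-catalysed addition of the phenol to the enol ether gives the oxanyl acetal, a directing group for lithiation that is more labile than the MOM ether; the acetal stereocentre is racemic and without consequence.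

Step 11
Reactants: 14 2-[3-methoxy-4-(methoxymethoxy)phenoxy]oxane (racemic)
Product: 17 2-bromo-3-methoxy-4-(methoxymethoxy)phenol, via aryllithium 15 (not isolated), via bromo oxanyl ether 16 (not isolated)
Conditions: n-BuLi, THF, −78 → 0 °C; BrCCl2CCl2Br, −78 °C → rt; aq. NH4Cl work-up; then PPTS (cat.), MeOH, 40 °C
Reagents that add atoms: 1,2-dibromo-1,1,2,2-tetrachloroethane, ClC(Cl)(Br)C(Cl)(Cl)Br
Why: Directed ortho-metalation at the carbon between the acetal oxygen and the methoxyl, which is activated by both as in 1,2,4-trialkoxybenzenes, then bromine transfer to the aryllithium; PPTS in methanol should cleave the oxanyl acetal and leave the MOM ether.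

Step 12
Reactants: 9 5,7-bis(benzyloxy)-6,8-dimethoxy-4-oxo-4H-chromene-3-carboxylic acid; 17 2-bromo-3-methoxy-4-(methoxymethoxy)phenol
Product: 18 2-bromo-3-methoxy-4-(methoxymethoxy)phenyl 5,7-bis(benzyloxy)-6,8-dimethoxy-4-oxo-4H-chromene-3-carboxylate
Conditions: DIC, DMAP (cat.), CH2Cl2, 0 °C → rt
Reagents that add atoms: none
Why: Steglich esterification through the O-acylisourea and the acylpyridinium ion; the neutral conditions spare the MOM ether, the benzyl ethers and the electrophilic C2 of the chromone.

Step 13
Reactants: 18 2-bromo-3-methoxy-4-(methoxymethoxy)phenyl 5,7-bis(benzyloxy)-6,8-dimethoxy-4-oxo-4H-chromene-3-carboxylate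
Product: 19 8,10-bis(benzyloxy)-1,9,11-trimethoxy-2-(methoxymethoxy)-6H,7H-chromeno[4,3-b]chromene-6,7-dione
Conditions: Pd(OAc)2 (10 mol %), PCy3·HBF4 (20 mol %), K2CO3, PivOH (30 mol %), dry DMA, 110 °C, argon
Reagents that add atoms: none
Why: Proposed new method: zerovalent palladium formed from Pd(OAc)2 and PCy3 should insert into the C1'–Br bond of 18, and after bromide–pivalate exchange the ester, once rotated into its s-trans form, holds the arylpalladium centre over C2–H of the pyranone. The C2–C1' bond can then form either by pivalate-assisted concerted metalation–deprotonation at C2–H and reductive elimination from a seven-membered palladacycle, or by 6-endo-trig carbopalladation of C2=C3, which leaves palladium on C3 as an enolate of the C4 ketone and the ester so that carbonate removes the C2 hydrogen and zerovalent palladium is released. The closest known reaction type is the palladium-catalysed intramolecular direct arylation of ortho-halogenated aryl esters to benzo[c]chromen-6-ones under the same acetate/phosphine/carbonate/pivalate system; a chromone-3-carboxylate as the C–H partner has not been shown. One ring is closed, the six-membered lactone made of C1', C2, C3, the carboxyl carbon, the ester oxygen and C6', in the endo mode with respect to C2=C3. No stereocentre and no stable axis is created, because the lactone bridge holds rings B and C close to coplanar. Site selectivity on ring B rests on the bromine at C1', the only carbon–halogen bond, and on the tether, which lets C1' and not C5' reach C2; on the other side C2–H is the only C–H within reach, since ring A is fully substituted and the benzyl C–H bonds would need a macrocyclic transition state. Chemoselectivity requires that the activated aryl ester survives carbonate at 110 °C, hence dry K2CO3, dry DMA and substoichiometric pivalic acid.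

Step 14
Reactants: 19 8,10-bis(benzyloxy)-1,9,11-trimethoxy-2-(methoxymethoxy)-6H,7H-chromeno[4,3-b]chromene-6,7-dione
Product: 20 8,10-dihydroxy-1,9,11-trimethoxy-2-(methoxymethoxy)-6H,7H-chromeno[4,3-b]chromene-6,7-dione
Conditions: H2 (1 atm), 10% Pd/C, THF/EtOAc, rt
Reagents that add atoms: none
Why: Hydrogenolysis of the two benzyl ethers; the tetrasubstituted C2=C3 bond, the aryl lactone and the MOM acetal should be inert, and freeing the 5- and 7-hydroxyls before the acid step biases any later reclosure of ring C toward the chelated 5-hydroxyflavone.

Step 15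
Reactants: 20 8,10-dihydroxy-1,9,11-trimethoxy-2-(methoxymethoxy)-6H,7H-chromeno[4,3-b]chromene-6,7-dione
Product: 23 2-(3,6-dihydroxy-2-methoxyphenyl)-5,7-dihydroxy-6,8-dimethoxy-4H-chromen-4-one, via MOM-free lactone 21 (not isolated), via flavone-3-carboxylic acid 22 (not isolated)
Conditions: HCl (2 M in MeOH), rt; evaporate; then 3 M aq. HCl/AcOH (1:2), 100 °C, argon
Reagents that add atoms: none
Why: Acetal cleavage in methanolic HCl removes the formaldehyde unit as its dimethyl acetal before heating; acid-catalysed lactone hydrolysis then gives 22, a β-keto acid on an sp2 carbon that loses CO2 after reversible addition of water to C2 (a 2-hydroxychromanone, the type of hydrolysis–decarboxylation known for chromone-3-carboxylates and 3-acyl-4-hydroxycoumarins), and dehydration restores the flavone. Reclosure through ring A oxygen is degenerate because the 5- and 8a-oxygens are flanked by identical methoxyls.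

## Compound list

1 | 2,6-dimethoxyphenol (syringol) | COc1cccc(OC)c1O | starting material
2 | 2-(benzyloxy)-1,3-dimethoxybenzene | COc1cccc(OC)c1OCc1ccccc1 | intermediate
3 | 3-(benzyloxy)-1,5-dibromo-2,4-dimethoxybenzene | COc1c(Br)cc(Br)c(OC)c1OCc1ccccc1 | intermediate
4 | 5-(benzyloxy)-4,6-dimethoxybenzene-1,3-diol | COc1c(O)cc(O)c(OC)c1OCc1ccccc1 | intermediate
5 | 1-[4-(benzyloxy)-2,6-dihydroxy-3,5-dimethoxyphenyl]ethan-1-iminium chloride | CC(=[NH2+])c1c(O)c(OC)c(OCc2ccccc2)c(OC)c1O.[Cl-] | intermediate
6 | 1-[4-(benzyloxy)-2,6-dihydroxy-3,5-dimethoxyphenyl]ethan-1-one | CC(=O)c1c(O)c(OC)c(OCc2ccccc2)c(OC)c1O | intermediate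
7 | 1-[2,4-bis(benzyloxy)-6-hydroxy-3,5-dimethoxyphenyl]ethan-1-one | CC(=O)c1c(O)c(OC)c(OCc2ccccc2)c(OC)c1OCc1ccccc1 | intermediate
8 | 5,7-bis(benzyloxy)-6,8-dimethoxy-4-oxo-4H-chromene-3-carbaldehyde | O=Cc1coc2c(OC)c(OCc3ccccc3)c(OC)c(OCc3ccccc3)c2c1=O | intermediate
9 | 5,7-bis(benzyloxy)-6,8-dimethoxy-4-oxo-4H-chromene-3-carboxylic acid | O=C(O)c1coc2c(OC)c(OCc3ccccc3)c(OC)c(OCc3ccccc3)c2c1=O | intermediate
10 | vanillin (4-hydroxy-3-methoxybenzaldehyde) | COc1cc(C=O)ccc1O | starting material
11 | 3-methoxy-4-(methoxymethoxy)benzaldehyde | COCOc1ccc(C=O)cc1OC | intermediate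
12 | 3-methoxy-4-(methoxymethoxy)phenyl formate | COCOc1ccc(OC=O)cc1OC | intermediate
13 | 3-methoxy-4-(methoxymethoxy)phenol | COCOc1ccc(O)cc1OC | intermediate
14 | 2-[3-methoxy-4-(methoxymethoxy)phenoxy]oxane (racemic) | COCOc1ccc(OC2CCCCO2)cc1OC | intermediate
15 | {2-methoxy-3-(methoxymethoxy)-6-[(oxan-2-yl)oxy]phenyl}lithium (racemic) | [Li]c1c(OC2CCCCO2)ccc(OCOC)c1OC | intermediate
16 | 2-[2-bromo-3-methoxy-4-(methoxymethoxy)phenoxy]oxane (racemic) | COCOc1ccc(OC2CCCCO2)c(Br)c1OC | intermediate
17 | 2-bromo-3-methoxy-4-(methoxymethoxy)phenol | COCOc1ccc(O)c(Br)c1OC | intermediate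
18 | 2-bromo-3-methoxy-4-(methoxymethoxy)phenyl 5,7-bis(benzyloxy)-6,8-dimethoxy-4-oxo-4H-chromene-3-carboxylate | O=C(Oc1ccc(OCOC)c(OC)c1Br)c1coc2c(OC)c(OCc3ccccc3)c(OC)c(OCc3ccccc3)c2c1=O | intermediate
19 | 8,10-bis(benzyloxy)-1,9,11-trimethoxy-2-(methoxymethoxy)-6H,7H-chromeno[4,3-b]chromene-6,7-dione | O=C1Oc2ccc(OCOC)c(OC)c2-c2oc3c(OC)c(OCc4ccccc4)c(OC)c(OCc4ccccc4)c3c(=O)c21 | intermediate
20 | 8,10-dihydroxy-1,9,11-trimethoxy-2-(methoxymethoxy)-6H,7H-chromeno[4,3-b]chromene-6,7-dione | O=C1Oc2ccc(OCOC)c(OC)c2-c2oc3c(OC)c(O)c(OC)c(O)c3c(=O)c21 | intermediate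
21 | 2,8,10-trihydroxy-1,9,11-trimethoxy-6H,7H-chromeno[4,3-b]chromene-6,7-dione | O=C1Oc2ccc(O)c(OC)c2-c2oc3c(OC)c(O)c(OC)c(O)c3c(=O)c21 | intermediate
22 | 2-(3,6-dihydroxy-2-methoxyphenyl)-5,7-dihydroxy-6,8-dimethoxy-4-oxo-4H-chromene-3-carboxylic acid | COc1c(O)ccc(O)c1-c1oc2c(OC)c(O)c(OC)c(O)c2c(=O)c1C(=O)O | intermediate
23 | 2-(3,6-dihydroxy-2-methoxyphenyl)-5,7-dihydroxy-6,8-dimethoxy-4H-chromen-4-one (5,7,3',6'-tetrahydroxy-6,8,2'-trimethoxyflavone) | COc1c(O)ccc(O)c1-c1cc(=O)c2c(O)c(OC)c(O)c(OC)c2o1 | target

## Step count and least certain steps

Total step count: 15. Longest linear sequence: 11 steps (steps 1 to 7, then 12 to 15); the ring B branch (steps 8 to 11) joins at step 12.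

**Step 13 (key step).**
- Most likely failure: cleavage of the activated aryl ester by carbonate, pivalate or traces of water before the C–C bond forms, because a phenyl ester of a β-keto-type acid is a good acyl donor at 110 °C.
- Further risks: slow oxidative addition at the di-ortho-substituted, electron-rich C–Br bond, leading to hydrodebromination, and reversible addition of free phosphine to the electrophilic C2.
- Fallback (Baker–Venkataraman, known chemistry): it sets out from 7 and 17 and returns at 23. 17 is benzylated (BnBr, K2CO3) to 1-(benzyloxy)-2-bromo-3-methoxy-4-(methoxymethoxy)benzene F1. Bromine–lithium exchange (n-BuLi, THF, −78 °C) and CO2 give 6-(benzyloxy)-2-methoxy-3-(methoxymethoxy)benzoic acid F2. Esterification with the phenol of 7 through a mixed anhydride (2,4,6-trichlorobenzoyl chloride, Et3N, DMAP) gives 2-acetyl-3,5-bis(benzyloxy)-4,6-dimethoxyphenyl 6-(benzyloxy)-2-methoxy-3-(methoxymethoxy)benzoate F3. Base-induced acyl migration (KOH, pyridine, 50 °C) gives 1-[2,4-bis(benzyloxy)-6-hydroxy-3,5-dimethoxyphenyl]-3-[6-(benzyloxy)-2-methoxy-3-(methoxymethoxy)phenyl]propane-1,3-dione F4. H2SO4 (cat.) in AcOH at 60 °C closes ring C through the only free phenol and removes the MOM group, giving 5,7-bis(benzyloxy)-2-[6-(benzyloxy)-3-hydroxy-2-methoxyphenyl]-6,8-dimethoxy-4H-chromen-4-one F5. Hydrogenolysis (H2, Pd/C) then gives 23.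

**Step 15.**
- Most likely failure: interchange of rings A and B. The decarboxylation passes through a hydrated, ring-opened 1,3-diketone flanked by two ortho-hydroxyaryl groups, so ring C could reclose through the ring B phenol.
- Further risks: incomplete decarboxylation because the hydroxy acid relactonises, and air oxidation of the hydroquinone ring.
- Fallback: it sets out from 19 and returns at 23. The lactone of 19 is opened with NaOMe in MeOH and the liberated phenoxide is trapped with BnBr, giving methyl 5,7-bis(benzyloxy)-2-[6-(benzyloxy)-2-methoxy-3-(methoxymethoxy)phenyl]-6,8-dimethoxy-4-oxo-4H-chromene-3-carboxylate F6, in which the ring B oxygen can no longer take part. Hot aqueous H2SO4 in AcOH hydrolyses the ester, decarboxylates and removes the MOM group, giving F5, the compound that the first fallback also reaches. Hydrogenolysis gives 23.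

**Step 11.**
- Most likely failure: competing lithiation ortho to the MOM ether (C5), because the MOM group is itself a directing group.
- Further risk: partial loss of the MOM ether during the acetal cleavage, which would leave two undifferentiated phenols.
- Fallback: it sets out from 13 and returns at 17, and uses a stronger directing group that is removed by base. 13 is carbamoylated (ClCONEt2, K2CO3, MeCN) to 3-methoxy-4-(methoxymethoxy)phenyl diethylcarbamate F7. Lithiation with s-BuLi/TMEDA in THF at −78 °C and quenching with BrCCl2CCl2Br give 2-bromo-3-methoxy-4-(methoxymethoxy)phenyl diethylcarbamate F8. NaOH in EtOH at reflux gives 17.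

**Step 3.**
- Most likely failure: incomplete exchange of the second bromide, diaryl ether formation between a phenoxide and unreacted bromide, and hydrodebromination, because the mono-phenoxide is an electron-rich, slow substrate.
- Fallback: it sets out from 3 and returns at 4. Double borylation (B2pin2, PdCl2(dppf), KOAc, dioxane, 90 °C) gives 2,2'-[5-(benzyloxy)-4,6-dimethoxy-1,3-phenylene]bis(4,4,5,5-tetramethyl-1,3,2-dioxaborolane) F9. Oxidation with H2O2/NaOH gives 4.

**Step 4.**
- Most likely failure: O-acylation to an imidate instead of C-acylation at the hindered carbon, or acid-induced loss of the benzyl ether.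
- Fallback: it sets out from 4 and returns at 7, and gives up the early benzyl group. Hydrogenolysis of 4 gives 2,4-dimethoxybenzene-1,3,5-triol F10. C-acetylation with AcOH/BF3·OEt2 at 80 °C gives 1-(2,4,6-trihydroxy-3,5-dimethoxyphenyl)ethan-1-one F11. BnBr (2 equiv) and K2CO3 in acetone alkylate the 4-hydroxyl and one of the two chelated hydroxyls, giving 7.

## Further compounds

F1 | step 13 | 1-(benzyloxy)-2-bromo-3-methoxy-4-(methoxymethoxy)benzene | COCOc1ccc(OCc2ccccc2)c(Br)c1OC
F2 | step 13 | 6-(benzyloxy)-2-methoxy-3-(methoxymethoxy)benzoic acid | COCOc1ccc(OCc2ccccc2)c(C(=O)O)c1OC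
F3 | step 13 | 2-acetyl-3,5-bis(benzyloxy)-4,6-dimethoxyphenyl 6-(benzyloxy)-2-methoxy-3-(methoxymethoxy)benzoate | CC(=O)c1c(OC(=O)c2c(OC)c(OCOC)ccc2OCc2ccccc2)c(OC)c(OCc2ccccc2)c(OC)c1OCc1ccccc1
F4 | step 13 | 1-[2,4-bis(benzyloxy)-6-hydroxy-3,5-dimethoxyphenyl]-3-[6-(benzyloxy)-2-methoxy-3-(methoxymethoxy)phenyl]propane-1,3-dione | COCOc1ccc(OCc2ccccc2)c(C(=O)CC(=O)c2c(O)c(OC)c(OCc3ccccc3)c(OC)c2OCc2ccccc2)c1OC
F5 | step 13 | 5,7-bis(benzyloxy)-2-[6-(benzyloxy)-3-hydroxy-2-methoxyphenyl]-6,8-dimethoxy-4H-chromen-4-one | COc1c(O)ccc(OCc2ccccc2)c1-c1cc(=O)c2c(OCc3ccccc3)c(OC)c(OCc3ccccc3)c(OC)c2o1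
F6 | step 15 | methyl 5,7-bis(benzyloxy)-2-[6-(benzyloxy)-2-methoxy-3-(methoxymethoxy)phenyl]-6,8-dimethoxy-4-oxo-4H-chromene-3-carboxylate | COCOc1ccc(OCc2ccccc2)c(-c2oc3c(OC)c(OCc4ccccc4)c(OC)c(OCc4ccccc4)c3c(=O)c2C(=O)OC)c1OC
F7 | step 11 | 3-methoxy-4-(methoxymethoxy)phenyl diethylcarbamate | CCN(CC)C(=O)Oc1ccc(OCOC)c(OC)c1
F8 | step 11 | 2-bromo-3-methoxy-4-(methoxymethoxy)phenyl diethylcarbamate | CCN(CC)C(=O)Oc1ccc(OCOC)c(OC)c1Br
F9 | step 3 | 2,2'-[5-(benzyloxy)-4,6-dimethoxy-1,3-phenylene]bis(4,4,5,5-tetramethyl-1,3,2-dioxaborolane) | COc1c(B2OC(C)(C)C(C)(C)O2)cc(B2OC(C)(C)C(C)(C)O2)c(OC)c1OCc1ccccc1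
F10 | step 4 | 2,4-dimethoxybenzene-1,3,5-triol | COc1c(O)cc(O)c(OC)c1O
F11 | step 4 | 1-(2,4,6-trihydroxy-3,5-dimethoxyphenyl)ethan-1-one | CC(=O)c1c(O)c(OC)c(O)c(OC)c1O
A1 | alternative 1 | 5,7-bis(benzyloxy)-2-[3,6-bis(benzyloxy)-2-methoxyphenyl]-6,8-dimethoxy-4H-chromen-4-one | COc1c(OCc2ccccc2)ccc(OCc2ccccc2)c1-c1cc(=O)c2c(OCc3ccccc3)c(OC)c(OCc3ccccc3)c(OC)c2o1
A2 | alternative 1 | 3,5-bis(benzyloxy)-2,4-dimethoxy-6-[(triphenylphosphoranylidene)acetyl]phenyl 3,6-bis(benzyloxy)-2-methoxybenzoate | COc1c(OCc2ccccc2)ccc(OCc2ccccc2)c1C(=O)Oc1c(OC)c(OCc2ccccc2)c(OC)c(OCc2ccccc2)c1C(=O)C=P(c1ccccc1)(c1ccccc1)c1ccccc1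
A3 | alternative 2 | 5,7-dihydroxy-6,8-dimethoxy-2-[2-methoxy-3,6-bis(methoxymethoxy)phenyl]-4H-chromen-4-one | COc1c(OCOC)ccc(OCOC)c1-c1cc(=O)c2c(O)c(OC)c(O)c(OC)c2o1
A4 | alternative 2 | 4-hydroxy-3,5-dimethoxy-6-{4-[2-methoxy-3,6-bis(methoxymethoxy)phenyl]-2-oxobut-3-yn-1-yl}-2H-pyran-2-one | COc1c(OCOC)ccc(OCOC)c1C#CC(=O)Cc1oc(=O)c(OC)c(O)c1OC
A5 | alternative 3 | 2-[5,7-bis(benzyloxy)-6,8-dimethoxy-4-oxo-4H-chromen-2-yl]-3-methoxy-1,4-benzoquinone | COC1=C(c2cc(=O)c3c(OCc4ccccc4)c(OC)c(OCc4ccccc4)c(OC)c3o2)C(=O)C=CC1=O
A6 | alternative 3 | 2-[5,7-bis(benzyloxy)-6,8-dimethoxy-4-oxo-4H-chromen-2-yl]-4-ethynyl-4-hydroxy-3-methoxycyclobut-2-en-1-one (racemic) | COC1=C(c2cc(=O)c3c(OCc4ccccc4)c(OC)c(OCc4ccccc4)c(OC)c3o2)C(=O)C1(O)C#C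
A7 | alternative 3 | dimethyl squarate (3,4-dimethoxycyclobut-3-ene-1,2-dione) | COC1=C(OC)C(=O)C1=O
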